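The target is 6,6'-diprenyl-1,3'-biindole. Unprimed atoms belong to the N-substituted indole and primed atoms (N1', C2', C3', C3a', C7a') to the NH-indole, with prenyl on C6 and on C6'.
Enabling feature: C3' in the pyrrole ring of the NH-indole is bonded to N1 of the other indole, so the C2'=C3' unit can be read as an alkyne that already hangs on N1.
Cuts: C2'–H is replaced by C2'–Si; C3'–C3a' and N1'–C2' are then cut together (o-iodoaniline plus silyl N-alkynylindole), followed by N1–C(sp) and finally the two aryl–CH2 bonds of the prenyl groups.
Forward: both benzene rings and the unprimed pyrrole ring are bought. Each arene is prenylated, the silylalkyne is attached to N1, the primed pyrrole ring (the only ring made) closes by palladium heteroannulation, and fluoride removes silicon.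
Stereochemistry: there is no stereocentre and both alkenes end in two methyl groups, so only regiochemistry counts (linear prenyl, silicon on C2', prenyl on C6').
Key step: step 5

Assumption: 2-bromo-5-iodoaniline and the other three starting materials are taken as catalogue chemicals. The aryl iodide needed for the annulation is made by halide exchange, because diazotisation media (nitrosating acid) would endanger the electron-rich prenyl alkene.

Step 1
Reactants: 1 6-bromoindole; 2 prenylboronic acid pinacol ester [4,4,5,5-tetramethyl-2-(3-methylbut-2-en-1-yl)-1,3,2-dioxaborolane]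
Product: 3 6-prenylindole [6-(3-methylbut-2-en-1-yl)-1H-indole]
Conditions: 2 (1.3 equiv), PdCl2(IPent)(3-chloropyridine) (2 mol %; IPent = 1,3-bis[2,6-di(pentan-3-yl)phenyl]imidazol-2-ylidene), 5 M aq KOH, THF, 70 °C
Reagents that add atoms: none
Why: Suzuki–Miyaura coupling of an aryl bromide with a 3,3-disubstituted allylboronate: the very bulky carbene ligand makes reductive elimination occur from the primary σ-allyl form of the allylpalladium intermediate, so the linear prenyl group and not the 1,1-dimethylallyl isomer should be attached at C6, and the free N–H is tolerated.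

Step 2
Reactants: 3 6-prenylindole; 4 (bromoethynyl)triisopropylsilane
Product: 5 6-prenyl-1-[(triisopropylsilyl)ethynyl]indole
Conditions: 4 (1.2 equiv), CuSO4·5H2O (20 mol %), 1,10-phenanthroline (40 mol %), K3PO4 (2 equiv), toluene, 85 °C
Reagents that add atoms: none
Why: Copper-catalysed N-alkynylation of an azole with a bromoalkyne (Ullmann-type C(sp)–N coupling): the indolide binds the phenanthroline-ligated copper through nitrogen and is joined there to the alkynyl group, which directs the bond to N1 rather than C3, while the bulky silyl cap resists base-induced desilylation and slows alkyne homocoupling.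

Step 3
Reactants: 6 2-bromo-5-iodoaniline; 2 prenylboronic acid pinacol ester
Product: 7 2-bromo-5-prenylaniline [2-bromo-5-(3-methylbut-2-en-1-yl)aniline]
Conditions: 2 (1.05 equiv), PdCl2(dppf) (3 mol %; dppf = 1,1'-bis(diphenylphosphino)ferrocene), K3PO4 (2 equiv), THF/H2O 9:1, 45 °C
Reagents that add atoms: none
Why: Chemoselective Suzuki–Miyaura coupling: at this temperature oxidative addition to the C–I bond meta to the amino group is far faster than to the electron-rich C–Br bond flanked by NH2, the chelating diphosphine does not favour a second insertion after the first coupling, and reductive elimination from the primary allyl terminus should give the linear prenyl isomer.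

Step 4
Reactants: 7 2-bromo-5-prenylaniline
Product: 8 2-iodo-5-prenylaniline [2-iodo-5-(3-methylbut-2-en-1-yl)aniline]
Conditions: NaI (2 equiv), CuI (5 mol %), trans-N,N'-dimethylcyclohexane-1,2-diamine (10 mol %), 1,4-dioxane, 110 °C
Reagents that add atoms: sodium iodide, [Na+].[I-]
Why: Copper-catalysed aromatic Finkelstein reaction: halide exchange at the diamine-ligated copper centre is an equilibrium pulled towards the iodide by the insolubility of NaBr in dioxane, the absence of base keeps the free amine from being arylated, and no acid or electrophilic iodine source ever meets the prenyl alkene.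

Step 5
Reactants: 8 2-iodo-5-prenylaniline; 5 6-prenyl-1-[(triisopropylsilyl)ethynyl]indole
Product: 9 6,6'-diprenyl-2'-(triisopropylsilyl)-1'H-1,3'-biindole
Conditions: 8 (1.2 equiv), Pd(OAc)2 (10 mol %), LiCl (1 equiv), Na2CO3 (3 equiv), dry DMF, 100 °C
Reagents that add atoms: none
Why: Larock heteroannulation, whose closest models are the annulations of o-iodoanilines and o-iodophenols with trialkylsilyl alkynes (triisopropylsilyl included) that deliver 2-silyl heterocycles. Zerovalent palladium generated from Pd(OAc)2 inserts into the C–I bond of 8, the chloride-ligated arylpalladium species binds the alkyne of 5, and syn-carbopalladation joins the aryl carbon (C3a') to the nitrogen-bearing alkyne carbon (C3') while palladium ends on the silyl-bearing carbon (C2'). The amino group then replaces halide on palladium with loss of HI to Na2CO3, and C–N reductive elimination from the six-membered azapalladacycle closes the five-membered pyrrole ring, so the ring arises by a [3+2] annulation with C3'–C3a' formed first and N1'–C2' second. The selectivity needed is the insertion regiochemistry, and steric and electronic bias agree: the triisopropylsilyl group avoids the short forming C–C bond and prefers the carbon on the long C–Pd bond, and donation from N1 makes its own alkyne carbon the more electrophilic terminus, the one the migrating aryl group attacks. The place of iodine in 8 (para to the prenyl group) fixes the prenyl group at C6', and the trisubstituted prenyl alkenes are much poorer insertion partners than the alkyne, so they should remain spectators. No stereocentre is created.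

Step 6
Reactants: 9 6,6'-diprenyl-2'-(triisopropylsilyl)-1'H-1,3'-biindole
Product: 10 6,6'-diprenyl-1'H-1,3'-biindole [6,6'-bis(3-methylbut-2-en-1-yl)-1'H-1,3'-biindole]
Conditions: Bu4NF (3 equiv, 1 M in THF, water-containing), THF, 60 °C
Reagents that add atoms: none
Why: Fluoride-mediated protodesilylation of a 2-silylindole: fluoride adds to silicon, the C2'–Si bond breaks because the sp2 carbanion next to N1' is a competent leaving group that is protonated by the water in the reagent, and the non-acidic medium should leave both prenyl groups and the N1–C3' bond untouched.

Compound list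
1 | 6-bromoindole | Brc1ccc2cc[nH]c2c1 | starting material
2 | prenylboronic acid pinacol ester | CC(C)=CCB1OC(C)(C)C(C)(C)O1 | starting material
3 | 6-prenylindole | CC(C)=CCc1ccc2cc[nH]c2c1 | intermediate
4 | (bromoethynyl)triisopropylsilane | CC(C)[Si](C#CBr)(C(C)C)C(C)C | starting material
5 | 6-prenyl-1-[(triisopropylsilyl)ethynyl]indole | CC(C)=CCc1ccc2ccn(C#C[Si](C(C)C)(C(C)C)C(C)C)c2c1 | intermediate
6 | 2-bromo-5-iodoaniline | Nc1cc(I)ccc1Br | starting material
7 | 2-bromo-5-prenylaniline | Nc1cc(CC=C(C)C)ccc1Br | intermediate
8 | 2-iodo-5-prenylaniline | Nc1cc(CC=C(C)C)ccc1I | intermediate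
9 | 6,6'-diprenyl-2'-(triisopropylsilyl)-1'H-1,3'-biindole | CC(C)=CCc1ccc2c(-n3ccc4ccc(CC=C(C)C)cc43)c([Si](C(C)C)(C(C)C)C(C)C)[nH]c2c1 | intermediate
10 | 6,6'-diprenyl-1'H-1,3'-biindole | CC(C)=CCc1ccc2c(-n3ccc4ccc(CC=C(C)C)cc43)c[nH]c2c1 | target

Total step count: 6.
Longest linear sequence: 4 steps (1, 2, 5, 6 or 3, 4, 5, 6).

Steps most likely to fail

Step 5. The bulk of the triisopropylsilyl group may slow alkyne insertion. Hydrodeiodination of the aniline and hydrolytic breakdown of the N-alkynylindole could then take over, or the insertion regiochemistry could erode. The fallback replaces the annulation by a C–N cross-coupling; it sets out from 3 and rejoins the route at 10. Iodination of 3 at C3 (I2, KOH, DMF, 0 °C) should give 3-iodo-6-prenylindole F1. This is sulfonylated at once (NaH, TsCl, THF) to 3-iodo-6-prenyl-1-tosylindole F2. Ullmann–Goldberg N-arylation of a second portion of 3 with F2 (CuI, trans-N,N'-dimethylcyclohexane-1,2-diamine, K3PO4, toluene, 110 °C) should give 6,6'-diprenyl-1'-tosyl-1,3'-biindole F3. KOH in MeOH/THF at reflux then removes the sulfonyl group to reach 10.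

Step 2. C–N coupling may be sluggish for an indole that carries no acceptor group, so that homocoupling consumes the bromoalkyne. The fallback builds the alkyne on nitrogen by addition and elimination; it sets out from 3 and rejoins the route at 5. Addition of 3 to dichloroacetylene formed in situ from trichloroethylene (Cs2CO3, DMF, 60 °C) should give 1-[(E)-1,2-dichlorovinyl]-6-prenylindole F4 by anti addition. n-BuLi (2.2 equiv, THF, −78 °C) then effects elimination and chlorine–lithium exchange to 1-(lithioethynyl)-6-prenylindole F5. This is silylated in the same flask with triisopropylsilyl triflate to give 5.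

Step 6. C–Si cleavage may be incomplete, because silicon is hindered by its isopropyl groups and by the indolyl group on C3'. Deprotonation of N1'–H by the basic fluoride also makes C2' a poorer leaving group, and forcing conditions could move the prenyl double bonds into conjugation. The fallback carries a smaller silyl group through the same bond-forming sequence; it sets out from 3 and rejoins the route at 10. Ethynyltriethylsilane is brominated (NBS, AgNO3 cat., acetone) to (bromoethynyl)triethylsilane F6. Coupling of F6 with 3 as in step 2 should give 6-prenyl-1-[(triethylsilyl)ethynyl]indole F7. Annulation of F7 with 8 as in step 5 should give 6,6'-diprenyl-2'-(triethylsilyl)-1'H-1,3'-biindole F8. Bu4NF in THF at room temperature should then suffice to reach 10.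

Further compounds
F1 | step 5 | 3-iodo-6-prenylindole | CC(C)=CCc1ccc2c(I)c[nH]c2c1
F2 | step 5 | 3-iodo-6-prenyl-1-tosylindole | CC(C)=CCc1ccc2c(I)cn(S(=O)(=O)c3ccc(C)cc3)c2c1
F3 | step 5 | 6,6'-diprenyl-1'-tosyl-1,3'-biindole | CC(C)=CCc1ccc2c(-n3ccc4ccc(CC=C(C)C)cc43)cn(S(=O)(=O)c3ccc(C)cc3)c2c1
F4 | step 2 | 1-[(E)-1,2-dichlorovinyl]-6-prenylindole | Cl/C=C(/Cl)n1ccc2ccc(CC=C(C)C)cc21
F5 | step 2 | 1-(lithioethynyl)-6-prenylindole | [Li]C#Cn1ccc2ccc(CC=C(C)C)cc21
F6 | step 6 | (bromoethynyl)triethylsilane | CC[Si](CC)(CC)C#CBr
F7 | step 6 | 6-prenyl-1-[(triethylsilyl)ethynyl]indole | CC(C)=CCc1ccc2ccn(C#C[Si](CC)(CC)CC)c2c1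
F8 | step 6 | 6,6'-diprenyl-2'-(triethylsilyl)-1'H-1,3'-biindole | CC(C)=CCc1ccc2c(-n3ccc4ccc(CC=C(C)C)cc43)c([Si](CC)(CC)CC)[nH]c2c1
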